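## The problem

Target 17 is a 1,5-oxygen-bridged diarylheptanoid: an oxan-4-one (O1, C2, C3, C4 carbonyl, C5, C6) carrying the guaiacyl ring A on C2 and, on C6, a two-carbon arm made of the carbinol C1′ and the methylene C2′ of the 4-hydroxyphenyl ring B. Only one ring has to be closed, so the real task is to build the chain C2–C3–C4–C5–C6–C1′–C2′ with oxygen on C2, C4, C6 and C1′ and then to join O1 to one of its two carbons. There are three stereocentres, C2 (S), C6 (R) and C1′ (S). C6 and C1′ form a vicinal erythro pair that no ring can control, so a reagent has to set them absolutely. C2 lies 1,3 to C6 across O1 and the required cis (diequatorial) arrangement is the thermodynamic one, so C6 can control C2. The functional groups are fragile in complementary ways: the ketone has an oxygen on each β-carbon and opens by retro-oxa-Michael elimination under base, the C2–O1 bond is a benzylic ether of a para-oxygenated arene that ionises in acid and can be hydrogenolysed, and the two phenols are easily oxidised. The feature that opens the structure is that C4 lies between two methylenes, C3 and C5, each next to an oxygen-bearing carbon. C4 is therefore a carbonyl dianion equivalent, and C2–C3 and C5–C6 are the carbons of two terminal epoxides.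

## Retrosynthesis

**17 to 16.** The two phenolic O–CH2Ph bonds are cut. Benzyl ethers are preferred to silyl ethers, which would not survive alkoxides in a polar medium or fluoride, and to methyl ethers, which could not be removed beside the ring A methoxy group. Precursor 16 differs from 17 only in these two groups. The forward hydrogenolysis has to spare the benzylic C2–O1 bond and the ketone, and has to come after all sulfur has left the molecule.

**16 to 15.** The C4 carbonyl is written as its 1,3-dithiane. This is the form in which C4 can act as a nucleophile twice, and it keeps the β,β′-dioxygenated ketone masked through the fluoride and acid steps where elimination would threaten. The forward step is a neutral thioacetal hydrolysis.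

**15 to 14.** The O1–C2 bond is cut, not its neighbour O1–C6. Closing at C6 would need an SN2 inversion at an unactivated secondary carbon flanked by the C1′ oxygen and would put a resolved stereocentre at risk. Closing at C2 uses a benzylic carbon whose cation is stabilised by the para-oxygen of ring A. Triol 14 has no ring and needs no defined configuration at C2. The forward reaction must ionise reversibly so that the 2,6-cis ring is reached under thermodynamic control and is preferred to the seven-membered ether through the C1′ hydroxyl.

**14 to 13.** Two O–Si bonds are cut. Bis-silyl ether 13 is exactly what the coupling delivers, so this disconnection only asks for fluoride cleavage.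

**13 to 9, 6 and 8.** Both C–C bonds at C4 are cut, C4–C5 and C3–C4.
- Against single-bond alternatives: an aldol cut at C3–C4 or C4–C5 would leave a free β-alkoxy ketone and pose a new stereochemical problem. The double cut at one carbon poses none, because each bond is formed by SN2 attack on an epoxide CH2.
- Simplification: the molecule falls into three pieces of similar size, the linchpin 9 (a commercial reagent), the chiral epoxide 6 carrying C6, C1′ and ring B, and the aryl oxirane 8 carrying C2 and ring A.
- Forward demands: the anion of 9 must open 6 first, silicon must then move from C4 to the C6 oxygen only on command, and the regenerated anion must open 8 at its unsubstituted carbon. Epoxide 6 is placed first because it is the valuable, limiting component. Oxirane 8 is placed second so that this acid-sensitive epoxide meets only an anion whose lithium is solvated.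

**6 to 5 to 4.** The O–Si bond is cut, then the oxirane oxygen is removed together with the absolute configuration. A Sharpless kinetic resolution of the racemic allylic alcohol 4 with the L-(+)-tartrate ligand gives the erythro epoxy alcohol 5, so C6 and C1′ are fixed in one operation on a small molecule. The TBS ether in 6 is chosen for two reasons: it is introduced without forming an alkoxide (no Payne rearrangement), and it is the same group the relay later places on the C6 oxygen, so a silyl shift between the two oxygens cannot change the outcome.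

**4 to 1 and 2.** The C1′–C2′ bond is cut. The benzylic Grignard reagent 3, made from chloride 1, adds to acrolein 2 and gives the whole carbon skeleton of this fragment in one step.

**8 to 7.** The oxirane CH2 (C3) is detached from the aldehyde carbon of 7. One methylene transfer from a sulfur ylide replaces a three-step enantioselective sequence. Nothing is lost, because the stereocentre of 8 becomes C2, which is ionised and reset when the ring closes. Oxirane 8 is therefore made as the racemate.

## Roads not taken

**Alternative 1: Maitland–Japp annulation.**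
- Cut: C5–C6 and O1–C6.
- Forward key step: with Yb(OTf)3 the δ-hydroxy β-keto ester A2 (C2 to C5, with a benzyl ester on C5) condenses at C5 with the α-silyloxy aldehyde A3 (C6, C1′, C2′). The C2 hydroxyl then adds to the alkylidene and closes the ring as A1.
- Merits: the ring and the C5–C6 bond form in one flask, and the reversible oxa-Michael step favours the cis ring. The benzyl ester would leave with the benzyl ethers by hydrogenolysis and decarboxylation, so the endgame is about two steps against four here. No sulfur, no HMPA and no cryogenic anion are needed.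
- Weak points: C6 is created in this step and is controlled only by C2 through the ring. C2 is a benzylic alcohol on a para-oxygenated arene held with a Lewis acid, which is the centre most likely to ionise. If C2 is lost, C6 follows it and the cis ring forms in the wrong sense relative to C1′. C1′ enters as the α-carbon of an enolisable aldehyde, and A2 needs its own enantioselective aldol.
- Comparison: this road is better in step count after the coupling and in forming the ring directly. The chosen plan sets against it that C6 and C1′, the two centres that cannot be repaired, are made together in 5 by one reagent-controlled epoxidation and are never reacting carbons afterwards. The only centre left to equilibrium is C2, which equilibrium sets correctly.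

**Alternative 2: catalytic asymmetric hetero-Diels–Alder reaction.**
- Cut: C2–C3 and O1–C6.
- Forward key step: the aryl aldehyde A6 (ring A as its acetate) adds across the termini of the chiral 2-silyloxy diene A5 under a chiral tridentate Schiff-base chromium chloride complex (trivalent chromium). The product is the dihydropyran A4, the C4 silyl enol ether.
- Merits: the ring, two bonds and both ring stereocentres arise in one step. The ketone appears as an enol ether, so no thioacetal and no unmasking step are needed. If the cycloaddition performed at a useful level of selectivity, this would be the shortest and most stereo-economic route.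
- Weak points: A6 is an electron-rich, weakly electrophilic aldehyde, and A5 has only one oxygen donor. The stereocentre of A5 sits on the reacting diene terminus, so the C6/C1′ relationship depends on matched double stereodifferentiation. A5 is hydrolytically labile and needs several steps from an aldehyde such as A3.
- Comparison: this road is better in brevity and in the number of stereocentres made per step. The chosen plan sets against it bond formations with no facial-selectivity question (SN2 at CH2 of epoxides 6 and 8) and well-known substrate classes.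

**Alternative 3: ring-closing metathesis.**
- Cut: C3–C4, as an alkene.
- Forward key step: second-generation Grubbs catalyst joins the vinyl group on C2 and the allyl group on C6 of the diene ether A8 to give the dihydropyran A7.
- Merits: the closure itself is dependable, tolerant of functional groups and free of strong base.
- Weak points: both C–O bonds of O1 must exist beforehand. A8 is an ether between two secondary carbons, one of them benzylic and allylic, so its SN1-prone formation would not control C2, and metathesis cannot correct it. A7 has no oxygen at C4, so an internal alkene would have to be oxygenated at C4 and not at C3 and then oxidised. This would be done on a compound whose C2–O1 bond is both allylic and benzylic.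
- Comparison: this road is better in operational simplicity. The chosen plan sets against it that the C4 oxidation level is present by construction in dithiane 13 and that C2 corrects itself when 15 is formed.

Key step: step 5

Remark on the chemistry: oxirane 8 is used as the racemate, so 13 and 14 are pairs of epimers at the benzylic carbinol carbon (the later C2) and carry the descriptor RS there; that carbon is ionised and fixed in step 7.

Step 1
Reactants: 1 1-(benzyloxy)-4-(chloromethyl)benzene; 2 acrolein
Product: 4 rac-1-[4-(benzyloxy)phenyl]but-3-en-2-ol, via Grignard reagent 3 (not isolated)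
Conditions: Mg (excess), Et2O, 0 °C, slow addition of 1; then 2, −78 → 0 °C; aq NH4Cl
Reagents that add atoms: none
Why: Grignard addition: benzylic magnesium chlorides add 1,2 to acrolein, and slow addition of 1 to excess Mg in Et2O keeps Wurtz homocoupling down. The carbinol carbon (later C1′) is formed racemic and is resolved in step 2.

Step 2
Reactants: 4 rac-1-[4-(benzyloxy)phenyl]but-3-en-2-ol
Product: 5 (1S)-2-[4-(benzyloxy)phenyl]-1-[(2R)-oxiran-2-yl]ethan-1-ol
Conditions: Ti(OiPr)4, L-(+)-DIPT, TBHP (0.45 equiv), 4 Å MS, CH2Cl2, −20 °C
Reagents that add atoms: tert-butyl hydroperoxide, CC(C)(C)OO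
Why: Sharpless kinetic resolution of a secondary allylic alcohol: with the L-(+)-tartrate the (S)-alcohol is the fast-reacting enantiomer and receives oxygen on the face that gives the erythro epoxy alcohol, so the catalyst fixes the oxirane carbon (later C6, R) and selects the carbinol (later C1′, S) in one operation. The hydroperoxide is kept below half an equivalent so that the slow (R)-enantiomer of 4 stays an alkene and is removed by chromatography.

Step 3
Reactants: 5 (1S)-2-[4-(benzyloxy)phenyl]-1-[(2R)-oxiran-2-yl]ethan-1-ol
Product: 6 tert-butyl{(1S)-2-[4-(benzyloxy)phenyl]-1-[(2R)-oxiran-2-yl]ethoxy}dimethylsilane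
Conditions: TBSCl, imidazole, DMF, rt
Reagents that add atoms: tert-butyldimethylsilyl chloride, CC(C)(C)[Si](C)(C)Cl
Why: Standard silylation of a secondary alcohol; no alkoxide is generated, so the terminal epoxide cannot move inward by Payne rearrangement and neither stereocentre is touched.

Step 4
Reactants: 7 4-(benzyloxy)-3-methoxybenzaldehyde
Product: 8 rac-2-[4-(benzyloxy)-3-methoxyphenyl]oxirane
Conditions: Me3SI, NaH, DMSO/THF, 0 °C → rt; extractive work-up, no silica
Reagents that add atoms: trimethylsulfonium iodide, C[S+](C)C.[I-]
Why: Corey–Chaykovsky epoxidation: dimethylsulfonium methylide adds to the aldehyde and the betaine closes with loss of dimethyl sulfide, a route well used for alkoxy-substituted benzaldehydes. The oxirane is deliberately racemic because its stereocentre is ionised in step 7.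

Step 5
Reactants: 9 2-(tert-butyldimethylsilyl)-1,3-dithiane; 6 tert-butyl{(1S)-2-[4-(benzyloxy)phenyl]-1-[(2R)-oxiran-2-yl]ethoxy}dimethylsilane; 8 rac-2-[4-(benzyloxy)-3-methoxyphenyl]oxirane
Product: 13 (1RS)-1-[4-(benzyloxy)-3-methoxyphenyl]-2-{2-[(2R,3S)-4-[4-(benzyloxy)phenyl]-2,3-bis(tert-butyldimethylsilyloxy)butyl]-1,3-dithian-2-yl}ethan-1-ol, via lithiated silyl dithiane 10 (not isolated), via lithium alkoxide 11 (not isolated), via Brook-rearranged dithiane anion 12 (not isolated)
Conditions: t-BuLi, Et2O, −78 → −45 °C; 6, Et2O, −78 → −25 °C; then 8 (excess), HMPA/Et2O, −78 → 0 °C; aq NH4Cl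
Reagents that add atoms: none
Why: t-BuLi deprotonates 9 to 10, which opens 6 by SN2 at its unsubstituted carbon (C5) and forms C4–C5; the resulting alkoxide 11 is inert in Et2O. HMPA then triggers the 1,4-Brook rearrangement (silicon from C4 to the C6 oxygen), and the regenerated anion 12 opens 8 at its CH2 (C3) and forms C3–C4, so that protonation gives 13 with the C6 oxygen silylated and the C2 oxygen free. The closest known reaction type is this same solvent-controlled anion relay coupling of a 2-silyl-1,3-dithiane with two different terminal epoxides. No ring is closed. No stereocentre is created: C6 and C1′ arrive unchanged from 6 because neither is a reacting carbon, and the carbinol carbon arrives in both configurations from racemic 8. The step needs attack at the terminal carbon of each epoxide, which is secured in 6 by the branched silyloxy-bearing neighbour and in 8 by the bulk of the tertiary anion together with HMPA, which draws lithium away from the oxirane oxygen and so suppresses benzylic opening and Meinwald rearrangement. It also needs the Brook rearrangement to wait until 6 is consumed, which the change from Et2O to HMPA secures; 6 is therefore the limiting first epoxide and 8 the excess second one. A 1,2 oxygen-to-oxygen silyl shift in 11 is harmless, since both groups are TBS and the relay drains whichever alkoxide sits on C6.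

Step 6
Reactants: 13 (1RS)-1-[4-(benzyloxy)-3-methoxyphenyl]-2-{2-[(2R,3S)-4-[4-(benzyloxy)phenyl]-2,3-bis(tert-butyldimethylsilyloxy)butyl]-1,3-dithian-2-yl}ethan-1-ol
Product: 14 (2S,3R)-1-[4-(benzyloxy)phenyl]-4-{2-[(2RS)-2-[4-(benzyloxy)-3-methoxyphenyl]-2-hydroxyethyl]-1,3-dithian-2-yl}butane-2,3-diol
Conditions: TBAF, THF, 0 °C → rt
Reagents that add atoms: none
Why: Fluoride cleavage of the two secondary TBS ethers; the dithiane, the benzyl ethers and all carbinol centres are inert to TBAF.

Step 7
Reactants: 14 (2S,3R)-1-[4-(benzyloxy)phenyl]-4-{2-[(2RS)-2-[4-(benzyloxy)-3-methoxyphenyl]-2-hydroxyethyl]-1,3-dithian-2-yl}butane-2,3-diol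
Product: 15 (8S,10R)-8-[4-(benzyloxy)-3-methoxyphenyl]-10-[(1S)-2-[4-(benzyloxy)phenyl]-1-hydroxyethyl]-9-oxa-1,5-dithiaspiro[5.5]undecane (the 1,3-dithiane of ketone 16)
Conditions: TsOH·H2O (cat.), CH2Cl2, rt
Reagents that add atoms: none
Why: Acid-catalysed dehydrative etherification of a 1,5-diol (SN1): the benzylic hydroxyl ionises to a cation stabilised by the para-benzyloxy group of ring A and the C6 hydroxyl captures it to close O1–C2, both C2 epimers of 14 converging on the same cation. The closure is reversible under these conditions, so C2 is set by C6 under thermodynamic control as the 2,6-cis (diequatorial) isomer. An axial group at C2 or C6 would be syn-axial to a dithiane sulfur on C4, and the seven-membered ether through the C1′ hydroxyl should be slower and is equally reversible.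

Step 8
Reactants: 15 (8S,10R)-8-[4-(benzyloxy)-3-methoxyphenyl]-10-[(1S)-2-[4-(benzyloxy)phenyl]-1-hydroxyethyl]-9-oxa-1,5-dithiaspiro[5.5]undecane
Product: 16 (2S,6R)-2-[4-(benzyloxy)-3-methoxyphenyl]-6-[(1S)-2-[4-(benzyloxy)phenyl]-1-hydroxyethyl]oxan-4-one
Conditions: MeI (excess), CaCO3, MeCN/H2O (9:1), 45 °C
Reagents that add atoms: water, O
Why: Alkylative hydrolysis of the dithiane: S-methylation, ring opening to the thionium ion and capture by water, with CaCO3 taking up the HI. No base strong enough for β-elimination of the new β,β′-dialkoxy ketone is present, and the benzyl ethers and the secondary alcohol are inert.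

Step 9
Reactants: 16 (2S,6R)-2-[4-(benzyloxy)-3-methoxyphenyl]-6-[(1S)-2-[4-(benzyloxy)phenyl]-1-hydroxyethyl]oxan-4-one
Product: 17 (2S,6R)-2-(4-hydroxy-3-methoxyphenyl)-6-[(1S)-1-hydroxy-2-(4-hydroxyphenyl)ethyl]oxan-4-one (CNP0222055.1)
Conditions: H2 (1 atm), 10% Pd/C, EtOAc, rt
Reagents that add atoms: none
Why: Hydrogenolysis of the two aryl benzyl ethers, which should cleave far faster than the dialkyl benzylic C2–O1 bond or the ketone reacts under neutral conditions at atmospheric pressure. The step follows step 8 so that no sulfur reaches the catalyst, and no stereocentre is affected.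

## Compound list

1 | 1-(benzyloxy)-4-(chloromethyl)benzene | ClCc1ccc(OCc2ccccc2)cc1 | starting material
2 | acrolein (prop-2-enal) | C=CC=O | starting material
3 | [4-(benzyloxy)benzyl]magnesium chloride | Cl[Mg]Cc1ccc(OCc2ccccc2)cc1 | intermediate (not isolated)
4 | rac-1-[4-(benzyloxy)phenyl]but-3-en-2-ol | C=CC(O)Cc1ccc(OCc2ccccc2)cc1 | intermediate
5 | (1S)-2-[4-(benzyloxy)phenyl]-1-[(2R)-oxiran-2-yl]ethan-1-ol | C1O[C@H]1[C@@H](O)Cc1ccc(OCc2ccccc2)cc1 | intermediate
6 | tert-butyl{(1S)-2-[4-(benzyloxy)phenyl]-1-[(2R)-oxiran-2-yl]ethoxy}dimethylsilane | C1O[C@H]1[C@@H](O[Si](C)(C)C(C)(C)C)Cc1ccc(OCc2ccccc2)cc1 | intermediate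
7 | 4-(benzyloxy)-3-methoxybenzaldehyde | COc1cc(C=O)ccc1OCc1ccccc1 | starting material
8 | rac-2-[4-(benzyloxy)-3-methoxyphenyl]oxirane | COc1cc(C2CO2)ccc1OCc1ccccc1 | intermediate
9 | 2-(tert-butyldimethylsilyl)-1,3-dithiane | CC(C)(C)[Si](C)(C)C1SCCCS1 | starting material
10 | 2-(tert-butyldimethylsilyl)-2-lithio-1,3-dithiane | [Li]C1([Si](C)(C)C(C)(C)C)SCCCS1 | intermediate (not isolated)
11 | lithium (2R,3S)-4-[4-(benzyloxy)phenyl]-3-(tert-butyldimethylsilyloxy)-1-[2-(tert-butyldimethylsilyl)-1,3-dithian-2-yl]butan-2-olate | CC(C)(C)[Si](C)(C)C1(C[C@H]([C@@H](O[Si](C)(C)C(C)(C)C)Cc2ccc(OCc3ccccc3)cc2)O[Li])SCCCS1 | intermediate (not isolated)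
12 | 2-[(2R,3S)-4-[4-(benzyloxy)phenyl]-2,3-bis(tert-butyldimethylsilyloxy)butyl]-2-lithio-1,3-dithiane | [Li]C1(C[C@H]([C@@H](O[Si](C)(C)C(C)(C)C)Cc2ccc(OCc3ccccc3)cc2)O[Si](C)(C)C(C)(C)C)SCCCS1 | intermediate (not isolated)
13 | (1RS)-1-[4-(benzyloxy)-3-methoxyphenyl]-2-{2-[(2R,3S)-4-[4-(benzyloxy)phenyl]-2,3-bis(tert-butyldimethylsilyloxy)butyl]-1,3-dithian-2-yl}ethan-1-ol (both C1 epimers) | COc1cc(C(O)CC2(C[C@H]([C@@H](O[Si](C)(C)C(C)(C)C)Cc3ccc(OCc4ccccc4)cc3)O[Si](C)(C)C(C)(C)C)SCCCS2)ccc1OCc1ccccc1 | intermediate
14 | (2S,3R)-1-[4-(benzyloxy)phenyl]-4-{2-[(2RS)-2-[4-(benzyloxy)-3-methoxyphenyl]-2-hydroxyethyl]-1,3-dithian-2-yl}butane-2,3-diol (both epimers at the benzylic carbinol) | COc1cc(C(O)CC2(C[C@H]([C@@H](O)Cc3ccc(OCc4ccccc4)cc3)O)SCCCS2)ccc1OCc1ccccc1 | intermediate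
15 | (8S,10R)-8-[4-(benzyloxy)-3-methoxyphenyl]-10-[(1S)-2-[4-(benzyloxy)phenyl]-1-hydroxyethyl]-9-oxa-1,5-dithiaspiro[5.5]undecane | COc1cc([C@@H]2CC3(C[C@H]([C@@H](O)Cc4ccc(OCc5ccccc5)cc4)O2)SCCCS3)ccc1OCc1ccccc1 | intermediate
16 | (2S,6R)-2-[4-(benzyloxy)-3-methoxyphenyl]-6-[(1S)-2-[4-(benzyloxy)phenyl]-1-hydroxyethyl]oxan-4-one | COc1cc([C@@H]2CC(=O)C[C@H]([C@@H](O)Cc3ccc(OCc4ccccc4)cc3)O2)ccc1OCc1ccccc1 | intermediate
17 | (2S,6R)-2-(4-hydroxy-3-methoxyphenyl)-6-[(1S)-1-hydroxy-2-(4-hydroxyphenyl)ethyl]oxan-4-one | COc1cc([C@@H]2CC(=O)C[C@H]([C@@H](O)Cc3ccc(O)cc3)O2)ccc1O | target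

## Step count and least certain steps

Total: 9 steps. Longest linear sequence: 8 steps (1 to 17 through steps 1, 2, 3, 5, 6, 7, 8 and 9); the branch from 7 adds one step.

**Step 5 (key step).**
- What may go wrong: premature Brook rearrangement while 6 is still present, so that anion 12 consumes a second molecule of 6; lithium-assisted ring opening or rearrangement of the electron-rich oxirane 8 in competition with SN2 attack at its CH2; or silyl transfer between the two neighbouring oxygens that leaves part of the material unable to relay.
- Fallback (from 6, rejoining at 12): the two C–C bonds are made in separate flasks by classical iterative dithiane alkylation. Commercial 1,3-dithiane is lithiated (n-BuLi, THF, −30 °C) to 2-lithio-1,3-dithiane F1, which opens 6 at C5 and gives (2R,3S)-4-[4-(benzyloxy)phenyl]-3-(tert-butyldimethylsilyloxy)-1-(1,3-dithian-2-yl)butan-2-ol F2. Any silyl-shifted regioisomer converges in the next operation. Silylation (TBSOTf, 2,6-lutidine, CH2Cl2) gives 2-[(2R,3S)-4-[4-(benzyloxy)phenyl]-2,3-bis(tert-butyldimethylsilyloxy)butyl]-1,3-dithiane F3. Deprotonation of isolated F3 (t-BuLi, THF/HMPA, −78 °C) gives 12, which is treated with 8 as in the last stage of step 5 to reach 13.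

**Step 7.**
- What may go wrong: loss of the benzylic cation by elimination to a styrene that does not re-enter the equilibrium, closure through the C1′ hydroxyl, or incomplete equilibration to the cis ring.
- Fallback (from 14 to 15): the ring is closed by reductive etherification, which sets C2 kinetically. Selective benzylic oxidation of 14 (MnO2, CH2Cl2) gives 1-[4-(benzyloxy)-3-methoxyphenyl]-2-{2-[(2R,3S)-4-[4-(benzyloxy)phenyl]-2,3-dihydroxybutyl]-1,3-dithian-2-yl}ethan-1-one F4, which is in equilibrium with its six-membered lactol. Et3SiH and BF3·OEt2 (CH2Cl2, −78 → −20 °C) reduce the derived oxocarbenium ion by axial hydride delivery and give the 2,6-cis ether 15.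

**Step 8.**
- What may go wrong: slow S-alkylation at the hindered spiro carbon, and acid-promoted opening of the benzylic C2–O1 bond or retro-oxa-Michael opening once the ketone is free.
- Fallback (from 14 to 16, bypassing 15): the order of unmasking and ring closure is reversed so that ring opening becomes part of the plan. Hydrolysis of the open-chain dithiane 14 (MeI, CaCO3, aq MeCN) gives (5R,6S)-1-[4-(benzyloxy)-3-methoxyphenyl]-7-[4-(benzyloxy)phenyl]-1,5,6-trihydroxyheptan-3-one F5. Acid (TsOH, CH2Cl2) dehydrates it to (1E,5R,6S)-1-[4-(benzyloxy)-3-methoxyphenyl]-7-[4-(benzyloxy)phenyl]-5,6-dihydroxyhept-1-en-3-one F6. Intramolecular oxa-Michael addition of the C6 hydroxyl then gives 16 under thermodynamic control.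

**Step 2.**
- What may go wrong: incomplete discrimination between the enantiomers of 4 at a useful conversion, which lowers the enantiomeric purity of 5 (the product of a kinetic resolution cannot exceed what the selectivity factor allows), and titanium-mediated opening of the terminal epoxide.
- Fallback (from 4 to 5): the resolution is run in recovery mode and the epoxidation is done separately. Ti(OiPr)4, D-(−)-DIPT and TBHP (0.6 equiv) leave (2S)-1-[4-(benzyloxy)phenyl]but-3-en-2-ol F7, while the (R)-enantiomer is consumed as (1R)-2-[4-(benzyloxy)phenyl]-1-[(2S)-oxiran-2-yl]ethan-1-ol F8 and discarded. Matched epoxidation of F7 (Ti(OiPr)4, L-(+)-DIPT, TBHP, CH2Cl2, −20 °C) then gives 5.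

**Step 4.**
- What may go wrong: rearrangement or oligomerisation of the acid-sensitive, electron-rich oxirane during isolation, and carry-over of DMSO or base into the water-sensitive key step.
- Fallback (from 7 to 8): Wittig methylenation (Ph3PCH3Br, KOtBu, THF) gives the storable styrene 1-(benzyloxy)-4-ethenyl-2-methoxybenzene F9. Epoxidation with DMDO in acetone at 0 °C gives 8 with only volatile by-products, so that it can be concentrated and used at once.

## Further compounds

F1 | step 5 | 2-lithio-1,3-dithiane | [Li]C1SCCCS1
F2 | step 5 | (2R,3S)-4-[4-(benzyloxy)phenyl]-3-(tert-butyldimethylsilyloxy)-1-(1,3-dithian-2-yl)butan-2-ol | O[C@H](CC1SCCCS1)[C@@H](O[Si](C)(C)C(C)(C)C)Cc1ccc(OCc2ccccc2)cc1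
F3 | step 5 | 2-[(2R,3S)-4-[4-(benzyloxy)phenyl]-2,3-bis(tert-butyldimethylsilyloxy)butyl]-1,3-dithiane | CC(C)(C)[Si](C)(C)O[C@H](CC1SCCCS1)[C@@H](O[Si](C)(C)C(C)(C)C)Cc1ccc(OCc2ccccc2)cc1
F4 | step 7 | 1-[4-(benzyloxy)-3-methoxyphenyl]-2-{2-[(2R,3S)-4-[4-(benzyloxy)phenyl]-2,3-dihydroxybutyl]-1,3-dithian-2-yl}ethan-1-one | COc1cc(C(=O)CC2(C[C@H]([C@@H](O)Cc3ccc(OCc4ccccc4)cc3)O)SCCCS2)ccc1OCc1ccccc1
F5 | step 8 | (5R,6S)-1-[4-(benzyloxy)-3-methoxyphenyl]-7-[4-(benzyloxy)phenyl]-1,5,6-trihydroxyheptan-3-one (both C1 epimers) | COc1cc(C(O)CC(=O)C[C@H]([C@@H](O)Cc2ccc(OCc3ccccc3)cc2)O)ccc1OCc1ccccc1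
F6 | step 8 | (1E,5R,6S)-1-[4-(benzyloxy)-3-methoxyphenyl]-7-[4-(benzyloxy)phenyl]-5,6-dihydroxyhept-1-en-3-one | COc1cc(/C=C/C(=O)C[C@H]([C@@H](O)Cc2ccc(OCc3ccccc3)cc2)O)ccc1OCc1ccccc1
F7 | step 2 | (2S)-1-[4-(benzyloxy)phenyl]but-3-en-2-ol | C=C[C@@H](O)Cc1ccc(OCc2ccccc2)cc1
F8 | step 2 | (1R)-2-[4-(benzyloxy)phenyl]-1-[(2S)-oxiran-2-yl]ethan-1-ol | C1O[C@@H]1[C@H](O)Cc1ccc(OCc2ccccc2)cc1
F9 | step 4 | 1-(benzyloxy)-4-ethenyl-2-methoxybenzene | COc1cc(C=C)ccc1OCc1ccccc1
A1 | alternative 1 | benzyl (2R,6S)-6-[4-(benzyloxy)-3-methoxyphenyl]-2-[(1S)-2-[4-(benzyloxy)phenyl]-1-(tert-butyldimethylsilyloxy)ethyl]-4-hydroxy-5,6-dihydro-2H-pyran-3-carboxylate | COc1cc([C@@H]2CC(O)=C(C(=O)OCc4ccccc4)[C@H]([C@@H](O[Si](C)(C)C(C)(C)C)Cc3ccc(OCc5ccccc5)cc3)O2)ccc1OCc1ccccc1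
A2 | alternative 1 | benzyl (5S)-5-[4-(benzyloxy)-3-methoxyphenyl]-5-hydroxy-3-oxopentanoate | COc1cc([C@@H](O)CC(=O)CC(=O)OCc2ccccc2)ccc1OCc1ccccc1
A3 | alternative 1 | (2S)-3-[4-(benzyloxy)phenyl]-2-(tert-butyldimethylsilyloxy)propanal | O=C[C@@H](O[Si](C)(C)C(C)(C)C)Cc1ccc(OCc2ccccc2)cc1
A4 | alternative 2 | 4-[(2S,6R)-6-[(1S)-2-[4-(benzyloxy)phenyl]-1-(tert-butyldimethylsilyloxy)ethyl]-4-(triethylsilyloxy)-3,6-dihydro-2H-pyran-2-yl]-2-methoxyphenyl acetate | COc1cc([C@@H]2CC(O[Si](CC)(CC)CC)=C[C@H]([C@@H](O[Si](C)(C)C(C)(C)C)Cc3ccc(OCc4ccccc4)cc3)O2)ccc1OC(C)=O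
A5 | alternative 2 | tert-butyl{[(2S,3E)-1-[4-(benzyloxy)phenyl]-5-(triethylsilyloxy)hexa-3,5-dien-2-yl]oxy}dimethylsilane | C=C(O[Si](CC)(CC)CC)/C=C/[C@@H](O[Si](C)(C)C(C)(C)C)Cc1ccc(OCc2ccccc2)cc1
A6 | alternative 2 | 4-formyl-2-methoxyphenyl acetate | COc1cc(C=O)ccc1OC(C)=O
A7 | alternative 3 | (2S,6R)-2-[4-(benzyloxy)-3-methoxyphenyl]-6-[(1S)-2-[4-(benzyloxy)phenyl]-1-(tert-butyldimethylsilyloxy)ethyl]-5,6-dihydro-2H-pyran | COc1cc([C@@H]2C=CC[C@H]([C@@H](O[Si](C)(C)C(C)(C)C)Cc3ccc(OCc4ccccc4)cc3)O2)ccc1OCc1ccccc1
A8 | alternative 3 | tert-butyl{[(2S,3R)-1-[4-(benzyloxy)phenyl]-3-{[(1S)-1-[4-(benzyloxy)-3-methoxyphenyl]prop-2-en-1-yl]oxy}hex-5-en-2-yl]oxy}dimethylsilane | COc1cc([C@H](C=C)O[C@H](CC=C)[C@@H](O[Si](C)(C)C(C)(C)C)Cc2ccc(OCc3ccccc3)cc2)ccc1OCc1ccccc1
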